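**Plan**

1. Labdane numbering is used: ring A = C1–C5 + C10, ring B = C5–C10, chain C11–C16, C17 = exocyclic CH2, C18 = CH2O, C19/C20 = methyls. Retrosynthetic cuts, in order: acetyl–O, C8=C17, C3–C4 (ring A), C2–C3, C9–C11, C1–C10. Finally C4 is re-bonded to C7, which reveals a pinane.
2. Enabling feature: quaternary C4 of ring A carries an oxygenated carbon (C18–O). This is the signature of a tertiary β-metaloxy radical from a 1,1-disubstituted epoxide. C4/C18/C19 hang on C5 of ring B as an oxidised isopropenyl group, and C4–C10 with C18, C19 and C20 are the ten carbons of verbenone.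
3. Forward: (+)-α-pinene is oxidised to (+)-verbenone. Vinyl (C1–C2) is added to C10 and the C11–C16 arm to C9, the only enolisable site because C7 is a bridgehead. Cleavage of the cyclobutane bond C4–C7 then turns the pinane into ring B with an isopropenyl group on C5.
4. Epoxidation, hydroformylation (C3 from CO) and hydrazone formation arm the precursor. Ring A closes last, by a Ti(III) epoxide-radical/tosylhydrazone cyclisation that leaves C3 as plain CH2. Saponification, methylenation and acetylation finish the route.
5. Stereochemistry: C5 comes from pinene. C10 is set by attack anti to the CMe2 bridge. C4 is set by a chair transition state (CH2O[Ti] equatorial, away from axial C20). C9 is set by equilibration to the equatorial epimer. C13 comes from methyl hydrogen (R)-3-methylglutarate.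

Key step: step 10

Remark: the epoxide carbon C4 in 10, 11 and 12 is a mixture of epimers and is written without a stereodescriptor, because both epimers give the same planar radical in step 10.
Remark: (1R,5R)-(+)-α-pinene of high enantiomeric purity and methyl hydrogen (R)-3-methylglutarate are taken as commercial.

**Step 1**
Reactants: 1 (1R,5R)-(+)-α-pinene
Product: 2 (1R,5R)-(+)-verbenone
Conditions: t-BuOOH (decane), Cr(CO)6 (cat.), MeCN, reflux
Reagents that add atoms: tert-butyl hydroperoxide, CC(C)(C)OO
Why: Metal-catalysed allylic oxidation with t-BuOOH, a reaction type well known for α-pinene, attacks the only allylic CH2 (the other allylic position is a bridgehead that cannot become part of an enone) and leaves both stereocentres untouched.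

**Step 2**
Reactants: 2 (1R,5R)-(+)-verbenone
Product: 3 (1R,4S,5S)-4,6,6-trimethyl-4-vinylbicyclo[3.1.1]heptan-2-one (vinyl anti to the CMe2 bridge)
Conditions: CH2=CHMgBr, CuBr·SMe2 (10 mol %), THF, −40 to 0 °C; aq. NH4Cl
Reagents that add atoms: vinylmagnesium bromide, C=C[Mg]Br
Why: Copper-catalysed 1,4-addition of a vinyl Grignard reagent, a reaction type known for verbenone, delivers C1–C2 to the face of C10 opposite to the CMe2 bridge, so that C20 ends syn to C4, which is the relative configuration of a trans-decalin.

**Step 3**
Reactants: 4 methyl hydrogen (R)-3-methylglutarate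
Product: 5 (S)-4-methyltetrahydro-2H-pyran-2-one
Conditions: LiBH4, THF, 0 °C to rt; then 2 M HCl
Reagents that add atoms: none
Why: In this chemoselective half-ester reduction LiBH4 reduces the ester but not the lithium carboxylate formed in situ, and acidification lactonises the hydroxy acid, so that the former ester carbon becomes C11 and the untouched stereocentre becomes 13S.

**Step 4**
Reactants: 5 (S)-4-methyltetrahydro-2H-pyran-2-one
Product: 6 methyl (R)-5-iodo-3-methylpentanoate
Conditions: Me3SiI, CH2Cl2, rt; then MeOH
Reagents that add atoms: iodotrimethylsilane, C[Si](C)(C)I; methanol, CO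
Why: In this known conversion of a lactone into an ω-iodo ester, iodide attacks the silyl-activated lactone by SN2 at the O–CH2 carbon (C11) and methanol turns the silyl ester into the methyl ester, without touching C13.

**Step 5**
Reactants: 3 4-vinyl pinanone; 6 methyl (R)-5-iodo-3-methylpentanoate
Product: 7 C9-alkylated pinanone (side chain anti to the CMe2 bridge, 9-epi)
Conditions: LDA, THF, −78 to 0 °C; then 6, DMPU, −40 °C to rt
Reagents that add atoms: none
Why: This enolate alkylation (SN2) is regiospecific because C7 is a cyclobutane bridgehead and the ketone can enolise only towards C9; the iodide should enter anti to the CMe2 bridge to give the 9-epi configuration shown, which is corrected in step 7.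

**Step 6**
Reactants: 7 C9-alkylated pinanone
Product: 8 ring-B enol acetate (C7=C8–OAc, isopropenyl on C5)
Conditions: BF3·OEt2, Zn(OAc)2, Ac2O, CH2Cl2, 0 °C to rt
Reagents that add atoms: acetic anhydride, CC(=O)OC(C)=O
Why: Lewis-acid-promoted fragmentation of the strained C4–C7 bond α to the ketone, known for 4,4-disubstituted nopinones, gives the C7=C8 enolate (trapped as acetate) and the tertiary C4 cation, which loses a methyl proton because a C4=C5 alkene would clash with quaternary C10, while C5, C9, C10 and C13 are not involved.

**Step 7**
Reactants: 8 ring-B enol acetate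
Product: 9 ring-B ketone (isopropenyl, vinyl and C9 side chain all equatorial, C20 axial)
Conditions: NaOMe (cat.), MeOH, rt to 40 °C
Reagents that add atoms: none
Why: Methoxide-catalysed transesterification frees the C8 ketone, and the same base equilibrates the now epimerisable C9 through the enolate to the epimer with the side chain equatorial (9α-H) in the chair that already holds isopropenyl and vinyl equatorial (thermodynamic epimerisation).

**Step 8**
Reactants: 9 ring-B ketone
Product: 10 epoxy ketone (C4/C18 epoxide, both C4 epimers)
Conditions: mCPBA, NaHCO3, CH2Cl2, 0 °C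
Reagents that add atoms: 3-chloroperoxybenzoic acid, O=C(OO)c1cccc(Cl)c1
Why: Prilezhaev epoxidation is chemoselective for the electron-richer 1,1-disubstituted isopropenyl alkene over the hindered monosubstituted vinyl group, and the missing facial control at C4 does not matter because this centre becomes planar in step 10.

**Step 9**
Reactants: 10 epoxy ketone
Product: 12 epoxy keto ester (E)-tosylhydrazone, via epoxy aldehyde 11 (not isolated)
Conditions: Rh(acac)(CO)2 (2 mol %), Xantphos (4 mol %), CO/H2 (1:1, 20 bar), toluene, 70 °C; vent; then TsNHNH2, MeOH, rt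
Reagents that add atoms: carbon monoxide, [C-]#[O+]; p-toluenesulfonyl hydrazide, Cc1ccc(cc1)S(=O)(=O)NN
Why: In this tandem hydroformylation–hydrazone formation a vinyl group on a quaternary carbon can give only the linear aldehyde (C3 from CO) under neutral conditions that spare epoxide, ketone and ester, and the unhindered aldehyde condenses with the hydrazide far faster than the flanked C8 ketone.

**Step 10**
Reactants: 12 epoxy keto ester (E)-tosylhydrazone
Product: 15 methyl (13S)-18-hydroxy-8-oxo-17-norlabdan-15-oate, via tosylhydrazide 13 (not isolated), via diazene 14 (not isolated)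
Conditions: Cp2TiCl2 (20 mol %), Mn dust, 2,4,6-collidine·HCl, THF (0.01 M), rt; filter, concentrate; then NaOAc, MeOH, 65 °C
Reagents that add atoms: none
Why: Proposed new method: Cp2Ti(III)Cl opens the 1,1-disubstituted epoxide homolytically at C4–O, so both C4 epimers converge on one planar tertiary β-titanoxy radical, which adds to C3 of the tosylhydrazone; the hydrazinyl radical is reduced by a second Ti(III) and protonated by collidinium to 13, and warm acetate expels sulfinate to give diazene 14, which loses N2 and leaves C3 as CH2, so the acceptor is traceless and the transient C3 centre is erased. The closest known reaction types are titanocene(III) epoxide–carbonyl and epoxide–nitrile radical cyclisations, the addition of tertiary radicals to sulfonylhydrazones followed by loss of sulfinate and N2 (olefin hydromethylation), and the collapse of N-alkyl-N'-tosylhydrazines in the Caglioti reduction; only their combination in a ring closure is new. Ring A (C1–C5, C10) closes 6-exo-trig by forming C3–C4 through a chair in which the C5–C4 and C10–C1 bonds are both equatorial on ring B, which can lead only to the trans-decalin. The one new permanent stereocentre, quaternary C4, is controlled by the axial C20 methyl on C10: the bulky CH2O[Ti] arm avoids the 1,3-diaxial position and ends equatorial (C18, α), while the small methyl becomes axial C19. The step needs the tertiary radical to reach the C=N carbon before it is reduced, disproportionates to the allylic alcohol or attacks the C8 ketone. The low Ti(III) concentration of the catalytic protocol, the high rate of radical addition to C=N acceptors, the pre-organised diequatorial arms and the boat geometry that attack on C8=O would require should secure this.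

**Step 11**
Reactants: 15 methyl (13S)-18-hydroxy-8-oxo-17-norlabdan-15-oate
Product: 16 (13S)-18-hydroxy-8-oxo-17-norlabdan-15-oic acid
Conditions: LiOH·H2O, THF/MeOH/H2O, rt; then 1 M HCl
Reagents that add atoms: lithium hydroxide, [Li+].[OH-]
Why: Standard saponification of the unhindered methyl ester is placed before methylenation so that the ylide meets an inert carboxylate, and the basic medium keeps C9 at its equatorial equilibrium position.

**Step 12**
Reactants: 16 (13S)-18-hydroxy-8-oxo-17-norlabdan-15-oic acid
Product: 17 (13S)-18-hydroxylabd-8(17)-en-15-oic acid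
Conditions: MePPh3Br (excess), KOt-Bu (excess), THF, 0 °C to reflux; then aq. KHSO4
Reagents that add atoms: methyltriphenylphosphonium bromide, C[P+](c1ccccc1)(c1ccccc1)c1ccccc1.[Br-]
Why: Wittig methylenation with excess ylide, well known for 8-oxo-labdanes, tolerates carboxylate and alkoxide, and because the ylide can reach C8 only from the α face left open in the equatorial C9 epimer, any residual axial epimer is drained through base-mediated enolisation.

**Step 13**
Reactants: 17 (13S)-18-hydroxylabd-8(17)-en-15-oic acid
Product: 19 (13S)-18-acetoxylabd-8(17)-en-15-oic acid (target), via mixed anhydride 18 (not isolated)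
Conditions: Ac2O, pyridine, DMAP (cat.), CH2Cl2, rt; then aq. NaHCO3, rt; acidify (KHSO4)
Reagents that add atoms: acetic anhydride, CC(=O)OC(C)=O
Why: DMAP-catalysed acetylation esterifies the primary neopentyl C18 alcohol, and the mixed anhydride formed at C15 is hydrolysed selectively in the aqueous bicarbonate work-up, which leaves the alkyl acetate and the exocyclic alkene intact.

**Compound list**

1 | (1R,5R)-(+)-α-pinene | CC1=CC[C@@H]2C[C@H]1C2(C)C | starting material
2 | (1R,5R)-(+)-verbenone | CC1=CC(=O)[C@@H]2C[C@H]1C2(C)C | intermediate
3 | (1R,4S,5S)-4,6,6-trimethyl-4-vinylbicyclo[3.1.1]heptan-2-one, vinyl anti to the CMe2 bridge | O=C1C[C@@](C)(C=C)[C@H]2C[C@@H]1C2(C)C | intermediate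
4 | methyl hydrogen (R)-3-methylglutarate | COC(=O)C[C@H](C)CC(=O)O | starting material
5 | (S)-4-methyltetrahydro-2H-pyran-2-one | O=C1C[C@@H](C)CCO1 | intermediate
6 | methyl (R)-5-iodo-3-methylpentanoate | ICC[C@H](C)CC(=O)OC | intermediate
7 | methyl (S)-3-methyl-5-(4,6,6-trimethyl-2-oxo-4-vinylbicyclo[3.1.1]hept-3-yl)pentanoate, chain on C9 anti to the CMe2 bridge (9-epi) | O=C1[C@@H](CC[C@H](C)CC(=O)OC)[C@@](C)(C=C)[C@H]2C[C@@H]1C2(C)C | intermediate
8 | ring-B enol acetate: C7=C8–OAc, C5 isopropenyl, C10 methyl/vinyl, C9 chain still 9-epi | CC(=O)OC1=CC[C@@H](C(C)=C)[C@](C)(C=C)[C@@H]1CC[C@H](C)CC(=O)OC | intermediate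
9 | methyl (S)-3-methyl-5-[2-methyl-6-oxo-3-(prop-1-en-2-yl)-2-vinylcyclohexyl]pentanoate; C5 isopropenyl, C10 vinyl and C9 chain equatorial, C20 axial | O=C1CC[C@@H](C(C)=C)[C@](C)(C=C)[C@H]1CC[C@H](C)CC(=O)OC | intermediate
10 | epoxy ketone, 2-methyloxiran-2-yl on C5 (both C4 epimers) | O=C1CC[C@@H](C2(C)CO2)[C@](C)(C=C)[C@H]1CC[C@H](C)CC(=O)OC | intermediate
11 | epoxy aldehyde, 3-oxopropyl (C1–C3) on C10 (both C4 epimers) | O=C1CC[C@@H](C2(C)CO2)[C@](C)(CCC=O)[C@H]1CC[C@H](C)CC(=O)OC | intermediate
12 | (E)-tosylhydrazone of 11 (both C4 epimers) | O=C1CC[C@@H](C2(C)CO2)[C@](C)(CC/C=N/NS(=O)(=O)c2ccc(C)cc2)[C@H]1CC[C@H](C)CC(=O)OC | intermediate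
13 | methyl (13S)-18-hydroxy-8-oxo-3β-(2-tosylhydrazinyl)-17-norlabdan-15-oate (C3 configuration of no consequence) | O=C1CC[C@H]2[C@](C)(CO)[C@@H](NNS(=O)(=O)c3ccc(C)cc3)CC[C@]2(C)[C@H]1CC[C@H](C)CC(=O)OC | intermediate
14 | corresponding 3-diazene | O=C1CC[C@H]2[C@](C)(CO)[C@@H](N=N)CC[C@]2(C)[C@H]1CC[C@H](C)CC(=O)OC | intermediate
15 | methyl (13S)-18-hydroxy-8-oxo-17-norlabdan-15-oate | O=C1CC[C@H]2[C@](C)(CO)CCC[C@]2(C)[C@H]1CC[C@H](C)CC(=O)OC | intermediate
16 | (13S)-18-hydroxy-8-oxo-17-norlabdan-15-oic acid | O=C1CC[C@H]2[C@](C)(CO)CCC[C@]2(C)[C@H]1CC[C@H](C)CC(=O)O | intermediate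
17 | (13S)-18-hydroxylabd-8(17)-en-15-oic acid | C=C1CC[C@H]2[C@](C)(CO)CCC[C@]2(C)[C@H]1CC[C@H](C)CC(=O)O | intermediate
18 | acetic (13S)-18-acetoxylabd-8(17)-en-15-oic anhydride | C=C1CC[C@H]2[C@](C)(COC(C)=O)CCC[C@]2(C)[C@H]1CC[C@H](C)CC(=O)OC(C)=O | intermediate
19 | (13S)-18-acetoxylabd-8(17)-en-15-oic acid | C=C1CC[C@H]2[C@](C)(COC(C)=O)CCC[C@]2(C)[C@H]1CC[C@H](C)CC(=O)O | target

**Step count**

Total step count: 13. Longest linear sequence: 11 (steps 1, 2 and 5–13). Steps 3 and 4 form the side-chain branch.

**Steps most likely to fail**

**Step 10.**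
- Risk: the tertiary radical may be reduced or may disproportionate to the allylic alcohol before it reaches the C=N carbon. Low-valent titanium may attack the N–N bond of the hydrazone. The hydrazide may collapse incompletely.
- Fallback (known chemistry, from 11 back to 15): step 9 is stopped before the hydrazide is added and epoxy aldehyde 11 is isolated. Titanocene(III) chloride (Cp2TiCl2, Mn, THF) then effects the known epoxide–aldehyde radical cyclisation to the 3β,18-diol F1. 1,1'-Thiocarbonyldiimidazole closes the six-membered cyclic thionocarbonate F2. Barton–McCombie-type reduction (Bu3SnH, AIBN, toluene, reflux) breaks the secondary C3–O bond in preference to the primary C18–O bond. Mild methanolysis of the remaining thiocarbonate returns 15.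

**Step 5.**
- Risk: SN2 attack may be slow at an enolate carbon next to quaternary C10. O-alkylation, E2 loss of HI from the iodide or Claisen attack on its ester may then take over.
- Fallback (from 3 back to 7): LDA/Me3SiCl gives the trimethylsilyl enol ether F3. Mukaiyama–Michael addition to methyl vinyl ketone (catalytic Lewis acid, −78 °C) gives the diketone F4, with the new chain again anti to the bridge. Horner–Wadsworth–Emmons olefination with trimethyl phosphonoacetate/NaH takes place at the unhindered methyl ketone and gives, after removal of the Z isomer, the (E)-enoate F5. Ligand-controlled copper hydride 1,4-reduction (CuH, chiral bisphosphine, PMHS), which leaves the vinyl group alone, sets 13S and returns 7. In this variant C13 comes from the catalyst instead of the chiral pool.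

**Step 6.**
- Risk: the C4 cation may be captured by acetate, may lose the wrong proton or may attack the neighbouring vinyl group.
- Fallback (from 7 back to 9, bypassing 8): iodotrimethylsilane (CH2Cl2, 0 °C) brings about the same C4–C7 heterolysis but traps the cation as iodide. Aqueous hydrolysis of the silyl enol ether gives the isolable tertiary iodide F6. A separate E2 elimination with DBU in warm toluene takes a methyl proton for steric reasons, and the base equilibrates C9 in the same pot, which gives 9.

**Further compounds**

F1 | step 10 | methyl (13S)-3β,18-dihydroxy-8-oxo-17-norlabdan-15-oate | O=C1CC[C@H]2[C@](C)(CO)[C@@H](O)CC[C@]2(C)[C@H]1CC[C@H](C)CC(=O)OC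
F2 | step 10 | 3β,18-cyclic thionocarbonate of F1 | O=C1CC[C@H]2[C@]3(C)COC(=S)O[C@H]3CC[C@]2(C)[C@H]1CC[C@H](C)CC(=O)OC
F3 | step 5 | trimethylsilyl enol ether (C8=C9) of 3 | C[Si](C)(C)OC1=C[C@@](C)(C=C)[C@H]2C[C@@H]1C2(C)C
F4 | step 5 | 3-(3-oxobutyl)-4,6,6-trimethyl-4-vinylbicyclo[3.1.1]heptan-2-one, chain anti to the CMe2 bridge | O=C1[C@@H](CCC(C)=O)[C@@](C)(C=C)[C@H]2C[C@@H]1C2(C)C
F5 | step 5 | methyl (E)-3-methyl-5-(4,6,6-trimethyl-2-oxo-4-vinylbicyclo[3.1.1]hept-3-yl)pent-2-enoate | O=C1[C@@H](CC/C(C)=C/C(=O)OC)[C@@](C)(C=C)[C@H]2C[C@@H]1C2(C)C
F6 | step 6 | ring-B ketone with 2-iodopropan-2-yl on C5 (9-epi) | O=C1CC[C@@H](C(C)(C)I)[C@](C)(C=C)[C@@H]1CC[C@H](C)CC(=O)OC
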